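**Plan**

- Cuts: the silyl ethers and tert-butyl ester; ring B at the lactone C1–O2 bond; ring A at C5a–C6 and C9–C9a (retro-Diels–Alder after adding a C7=C8 double bond) into dienal 25 and silyloxy diene 19; the ester of 19 at its O–CH2 bond into acid 11 and chloroketone 17; ring C by a second retro-Diels–Alder into diene 3 and methyl vinyl ketone.
- Enabling feature: in ring A (C5a, C6, C7, C8, C9, C9a) the tertiary carbinol C9 and the isopropyl-bearing C6 flank C9a and C5a, which lie α and β to the lactone carbonyl C1. With C7=C8 added, ring A is the endo adduct of a 1-oxygenated diene (C6=C7–C8=C9–O) and an E-enal (C5a=C9a–C1HO).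
- Forward order: ring C (step 2), then its side chain and the ester link (steps 3–11), then ring A (step 15, which joins the ring C fragment, the diene and the future ring B chain), then ring B by lactonisation (step 18), then alkene reduction and deprotection.
- Stereochemistry: the cis pair of ring C comes from a catalyst-controlled endo Diels–Alder reaction. All four stereocentres of ring A come from one catalyst-controlled endo Diels–Alder reaction (E-enal, E-alkene and Z-enol silane geometries). The trisubstituted alkenes come from Wittig/Stille chemistry and a Morita–Baylis–Hillman transposition.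

Key step: step 15

Remarks: TBS = tert-butyldimethylsilyl. Core locants are those of 2-benzoxepine (ring A = carbocycle C5a–C9a, ring B = lactone, ring C = cyclohexene of the ester part). A = (2E)-2-(TBSO-methyl)-3-[(1R,6R)-3-(TBSO-methyl)-6-(prop-1-en-2-yl)cyclohex-2-en-1-yl]prop-2-enoyl; A′ = the same acyl group with (1R,6S)-6-(propan-2-yl).
Assumption: in step 2 the sense of induction is taken from the α-C–H···O binding model that holds for acrylates; the antipodal catalyst is equally accessible.

**Route**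

Step 1
Reactants: 1 tert-butyldimethyl(prop-2-yn-1-yloxy)silane; 2 allyl acetate
Product: 3 (2E)-4-(TBSO-methyl)penta-2,4-dien-1-yl acetate
Conditions: second-generation Grubbs catalyst RuCl2(=CHPh)(PCy3)(H2IMes) (5 mol %), 2 (3 equiv), CH2Cl2, 40 °C
Reagents that add atoms: none
Why: Cross enyne metathesis of a terminal alkyne with a terminal alkene should give the 2-substituted 1,3-diene with the E isomer favoured under the equilibrating catalyst; the minor Z isomer cannot reach the cisoid conformation and is left behind in step 2.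

Step 2
Reactants: 3 (2E)-4-(TBSO-methyl)penta-2,4-dien-1-yl acetate; 4 but-3-en-2-one
Product: 5 [(1S,6R)-6-acetyl-3-(TBSO-methyl)cyclohex-2-en-1-yl]methyl acetate
Conditions: (S)-1-(2-methylphenyl)-3,3-diphenyltetrahydro-1H,3H-pyrrolo[1,2-c][1,3,2]oxazaborole (20 mol %), HNTf2 (16 mol %), CH2Cl2, −78 → −40 °C
Reagents that add atoms: none
Why: Oxazaborolidinium-catalysed Diels–Alder reaction of an enone with an acyclic diene: the 2-substituent and the 4-substituent of the diene both place the acetyl carbon next to the acetoxymethyl carbon, the Lewis-acid-bound acetyl group sits endo so that the two groups end up cis, and the S catalyst should expose the si face of the enone α-carbon, which fixes both new stereocentres.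

Step 3
Reactants: 5 [(1S,6R)-6-acetyl-3-(TBSO-methyl)cyclohex-2-en-1-yl]methyl acetate
Product: 6 [(1S,6R)-3-(TBSO-methyl)-6-(prop-1-en-2-yl)cyclohex-2-en-1-yl]methyl acetate
Conditions: Ph3PCH3Br, KN(SiMe3)2, THF, −78 → 0 °C
Reagents that add atoms: methyltriphenylphosphonium bromide, C[P+](c1ccccc1)(c1ccccc1)c1ccccc1.[Br-]
Why: Wittig methylenation of the methyl ketone; the non-stabilised ylide should attack the ketone far faster than the acetate and, at low temperature, should not epimerise the cis α-stereocentre.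

Step 4
Reactants: 6 [(1S,6R)-3-(TBSO-methyl)-6-(prop-1-en-2-yl)cyclohex-2-en-1-yl]methyl acetate
Product: 7 [(1S,6R)-3-(TBSO-methyl)-6-(prop-1-en-2-yl)cyclohex-2-en-1-yl]methanol
Conditions: K2CO3 (0.2 equiv), MeOH, 0 °C → rt
Reagents that add atoms: none
Why: Base-catalysed transesterification with methanol should remove the primary acetate while the silyl ether and both alkenes stay inert.

Step 5
Reactants: 7 [(1S,6R)-3-(TBSO-methyl)-6-(prop-1-en-2-yl)cyclohex-2-en-1-yl]methanol
Product: 9 ethyl (2Z)-2-bromo-3-[(1S,6R)-3-(TBSO-methyl)-6-(prop-1-en-2-yl)cyclohex-2-en-1-yl]prop-2-enoate, via aldehyde 8 (not isolated)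
Conditions: Dess–Martin periodinane, pyridine, CH2Cl2, 0 °C; then Ph3P=CHCO2Et/NBS (premixed at −20 °C), CH2Cl2, −20 °C → rt
Reagents that add atoms: ethyl (triphenylphosphoranylidene)acetate, CCOC(=O)C=P(c1ccccc1)(c1ccccc1)c1ccccc1; N-bromosuccinimide, O=C1CCC(=O)N1Br
Why: Dess–Martin oxidation followed in the same flask by Wittig olefination with the bromo ylide formed from the stabilised ylide and NBS; the weakly basic ylide should trap the epimerisable β,γ-unsaturated aldehyde before it isomerises and should give mainly the Z bromoalkene (ring trans to the ester).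

Step 6
Reactants: 9 ethyl (2Z)-2-bromo-3-[(1S,6R)-3-(TBSO-methyl)-6-(prop-1-en-2-yl)cyclohex-2-en-1-yl]prop-2-enoate
Product: 10 ethyl (2E)-2-(hydroxymethyl)-3-[(1R,6R)-3-(TBSO-methyl)-6-(prop-1-en-2-yl)cyclohex-2-en-1-yl]prop-2-enoate
Conditions: Bu3SnCH2OH, Pd(PPh3)4 (5 mol %), 1,4-dioxane, 90 °C
Reagents that add atoms: (tributylstannyl)methanol, CCCC[Sn](CCCC)(CCCC)CO
Why: Stille hydroxymethylation of the α-bromo enoate should proceed with retention of alkene geometry, so the hydroxymethyl group ends up cis to the ring.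

Step 7
Reactants: 10 ethyl (2E)-2-(hydroxymethyl)-3-[(1R,6R)-3-(TBSO-methyl)-6-(prop-1-en-2-yl)cyclohex-2-en-1-yl]prop-2-enoate
Product: 11 (2E)-2-(hydroxymethyl)-3-[(1R,6R)-3-(TBSO-methyl)-6-(prop-1-en-2-yl)cyclohex-2-en-1-yl]prop-2-enoic acid
Conditions: LiOH, THF/H2O, rt; then 1 M HCl to pH 3
Reagents that add atoms: lithium hydroxide, [Li+].[OH-]
Why: Saponification of the ethyl ester; the silyl ether and the γ-stereocentre should be stable to aqueous hydroxide.

Step 8
Reactants: 12 3-methylbutanal; 13 malonic acid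
Product: 14 (3E)-5-methylhex-3-enoic acid
Conditions: NEt3 (1.5 equiv), 90 °C
Reagents that add atoms: none
Why: Deconjugative Knoevenagel–Doebner condensation; decarboxylation of the alkylidene malonate through its β,γ-unsaturated tautomer should give the (E)-alk-3-enoic acid.

Step 9
Reactants: 14 (3E)-5-methylhex-3-enoic acid
Product: 17 (4E)-1-chloro-6-methylhept-4-en-2-one, via acid chloride 15 (not isolated), via diazoketone 16 (not isolated)
Conditions: (COCl)2, DMF (cat.), CH2Cl2, 0 °C → rt; then Me3SiCHN2, MeCN/THF, 0 °C; then HCl (4 M in 1,4-dioxane), 0 °C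
Reagents that add atoms: (trimethylsilyl)diazomethane, C[Si](C)(C)C=[N+]=[N-]; hydrogen chloride, Cl
Why: Nierenstein-type homologation: acylation of the diazoalkane gives the α-diazoketone, which HCl should convert into the chloromethyl ketone with loss of N2, and the β,γ-alkene stays in place because no base is used.

Step 10
Reactants: 11 (2E)-2-(hydroxymethyl)-3-[(1R,6R)-3-(TBSO-methyl)-6-(prop-1-en-2-yl)cyclohex-2-en-1-yl]prop-2-enoic acid; 17 (4E)-1-chloro-6-methylhept-4-en-2-one
Product: 18 (4E)-6-methyl-2-oxohept-4-en-1-yl (2E)-2-(hydroxymethyl)-3-[(1R,6R)-3-(TBSO-methyl)-6-(prop-1-en-2-yl)cyclohex-2-en-1-yl]prop-2-enoate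
Conditions: Cs2CO3 (0.5 equiv), NaI (10 mol %), DMF, 0 °C → rt
Reagents that add atoms: none
Why: SN2 alkylation of the caesium carboxylate by the α-chloroketone (phenacyl-ester-type esterification) should be selective for the carboxylate over the free primary alcohol, and the weak base should not move the β,γ-alkene into conjugation.

Step 11
Reactants: 18 (4E)-6-methyl-2-oxohept-4-en-1-yl (2E)-2-(hydroxymethyl)-3-[(1R,6R)-3-(TBSO-methyl)-6-(prop-1-en-2-yl)cyclohex-2-en-1-yl]prop-2-enoate
Product: 19 (2Z,4E)-2-(TBSO)-6-methylhepta-2,4-dien-1-yl ester of acid A–OH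
Conditions: TBSOTf (2.5 equiv), NEt3 (4 equiv), CH2Cl2, −78 → 0 °C
Reagents that add atoms: tert-butyldimethylsilyl trifluoromethanesulfonate, CC(C)(C)[Si](C)(C)OS(=O)(=O)C(F)(F)F
Why: Silylation of the primary alcohol and soft enolisation of the ketone toward the doubly activated allylic CH2 should give the conjugated silyl dienol ether; the Z enol silane (oxygen cis to the diene chain) is expected because it avoids allylic strain between the acyloxymethyl group and the vinyl substituent, and the preset E alkene is untouched.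

Step 12
Reactants: 20 (2E)-4,4-dimethoxybut-2-enal; 21 tert-butyl acrylate
Product: 22 tert-butyl (4E)-3-hydroxy-6,6-dimethoxy-2-methylidenehex-4-enoate (racemic)
Conditions: DABCO (0.5 equiv), 1,4-dioxane/H2O (1:1), rt
Reagents that add atoms: none
Why: Morita–Baylis–Hillman reaction; the ammonium enolate of the acrylate should add 1,2 to the unhindered enal, and the acetal is stable to the amine.

Step 13
Reactants: 22 tert-butyl (4E)-3-hydroxy-6,6-dimethoxy-2-methylidenehex-4-enoate
Product: 24 tert-butyl (2E,4E)-2-(acetoxymethyl)-6,6-dimethoxyhexa-2,4-dienoate, via secondary acetate 23 (not isolated)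
Conditions: Ac2O, DMAP (5 mol %), pyridine, CH2Cl2, 0 °C; then DABCO (0.5 equiv), 40 °C
Reagents that add atoms: acetic anhydride, CC(=O)OC(C)=O
Why: Acetylation and amine-mediated allylic transposition (SN2′–SN2′) of the Morita–Baylis–Hillman acetate; the primary acetate of the fully conjugated dienoate is the thermodynamic product and should form with the ester trans to the chain, so the stereocentre of 22 is erased.

Step 14
Reactants: 24 tert-butyl (2E,4E)-2-(acetoxymethyl)-6,6-dimethoxyhexa-2,4-dienoate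
Product: 25 tert-butyl (2E,4E)-2-(acetoxymethyl)-6-oxohexa-2,4-dienoate
Conditions: 1 M HCl, THF, 0 °C → rt
Reagents that add atoms: water, O
Why: Acid-catalysed acetal hydrolysis; the tert-butyl ester and the allylic acetate should survive dilute acid at room temperature, and the E,E geometry is the thermodynamic one.

Step 15
Reactants: 19 (2Z,4E)-2-(TBSO)-6-methylhepta-2,4-dien-1-yl ester of A–OH; 25 tert-butyl (2E,4E)-2-(acetoxymethyl)-6-oxohexa-2,4-dienoate
Product: 26 tert-butyl (2E)-2-(acetoxymethyl)-3-[(1S,2S,5S,6S)-5-(TBSO)-6-formyl-2-(propan-2-yl)-5-(A-oxymethyl)cyclohex-3-en-1-yl]prop-2-enoate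
Conditions: (5R)-5-benzyl-2,2,3-trimethylimidazolidin-4-one·CF3CO2H (20 mol %), CH2Cl2, H2O (2 equiv), −40 → −20 °C
Reagents that add atoms: none
Why: Proposed new method: condensation of the first-generation imidazolidinone with the aldehyde of 25 gives an E-iminium ion that lowers the LUMO of the disubstituted C=C only, and the cisoid Z,E-silyloxy diene 19 should add across it in a concerted, asynchronous [4+2] cycloaddition in which the bond from the isopropyl-bearing diene terminus to the enal β-carbon (future C5a–C6) runs ahead of the bond from the silyloxy carbon to the α-carbon (future C9–C9a). The closest known reaction type is the imidazolidinone-catalysed endo Diels–Alder reaction of E-enals with 1-acetoxybutadiene; a ketone-derived 1-silyloxy diene with a fully substituted oxygen-bearing terminus has so far been used only in thermal and Lewis-acid cycloadditions (1,3-bis(silyloxy)dienes, 1-alkoxy-1-silyloxy dienes). Ring A is closed as a cyclohexene in the suprafacial [4+2] mode; should the process turn stepwise, vinylogous Mukaiyama–Michael addition followed by six-membered closure of the enamine carbon onto the silyloxocarbenium ion gives the same product from the cisoid diene. C5a and C9a come out trans because the dienophile is E, and their absolute configuration follows from the benzyl group of the catalyst shielding one face of the iminium ion so that the diene adds to the re face of the α-carbon; C6 follows from the E geometry of the diene C=C and C9 from the Z geometry of the enol silane (oxygen inside, acyloxymethyl outside), both read through the endo transition state with the iminium carbon under the diene. The step needs regioselectivity (largest HOMO coefficient at the diene terminus remote from oxygen meets the iminium β-carbon), chemoselectivity for the disubstituted over the trisubstituted C=C of 25 and for cycloaddition over open-chain Michael addition or desilylation (low temperature, weak acid co-catalyst, little water), and endo selectivity (oxygen is the smallest possible inside substituent and faces only the exo hydrogen).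

Step 16
Reactants: 26 tert-butyl (2E)-2-(acetoxymethyl)-3-[(1S,2S,5S,6S)-5-(TBSO)-6-formyl-2-(propan-2-yl)-5-(A-oxymethyl)cyclohex-3-en-1-yl]prop-2-enoate
Product: 27 (1S,2S,5S,6S)-6-[(1E)-2-(acetoxymethyl)-3-tert-butoxy-3-oxoprop-1-en-1-yl]-2-(TBSO)-5-(propan-2-yl)-2-(A-oxymethyl)cyclohex-3-ene-1-carboxylic acid
Conditions: NaClO2, NaH2PO4, 2-methylbut-2-ene, tBuOH/H2O, 0 °C → rt
Reagents that add atoms: sodium chlorite, [Na+].[O-]Cl=O
Why: Pinnick oxidation should convert the hindered aldehyde into the acid without epimerisation (the carboxyl is already trans to its ring neighbour), and the alkene scavenger protects the C=C bonds from hypochlorite.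

Step 17
Reactants: 27 (1S,2S,5S,6S)-6-[(1E)-2-(acetoxymethyl)-3-tert-butoxy-3-oxoprop-1-en-1-yl]-2-(TBSO)-5-(propan-2-yl)-2-(A-oxymethyl)cyclohex-3-ene-1-carboxylic acid
Product: 28 (1S,2S,5S,6S)-6-[(1E)-3-tert-butoxy-2-(hydroxymethyl)-3-oxoprop-1-en-1-yl]-2-(TBSO)-5-(propan-2-yl)-2-(A-oxymethyl)cyclohex-3-ene-1-carboxylic acid
Conditions: K2CO3 (1.5 equiv), MeOH, 0 °C; then 0.5 M HCl to pH 4
Reagents that add atoms: none
Why: Methanolysis of the unhindered primary allylic acetate should be much faster than that of the neopentyl-type enoate, the tert-butyl ester or the silyl ethers.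

Step 18
Reactants: 28 (1S,2S,5S,6S)-6-[(1E)-3-tert-butoxy-2-(hydroxymethyl)-3-oxoprop-1-en-1-yl]-2-(TBSO)-5-(propan-2-yl)-2-(A-oxymethyl)cyclohex-3-ene-1-carboxylic acid
Product: 29 tert-butyl (5aS,6S,9S,9aS)-9-(TBSO)-1-oxo-6-(propan-2-yl)-9-(A-oxymethyl)-1,3,5a,6,9,9a-hexahydro-2-benzoxepine-4-carboxylate
Conditions: 2-methyl-6-nitrobenzoic anhydride, DMAP, toluene (2 mM, slow addition), rt → 50 °C
Reagents that add atoms: none
Why: Shiina lactonisation; the mixed anhydride should acylate the primary allylic alcohol, which lies cis to the ring on the side-chain alkene and next to the trans-disposed carboxyl, to close the seven-membered ring B.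

Step 19
Reactants: 29 tert-butyl (5aS,6S,9S,9aS)-9-(TBSO)-1-oxo-6-(propan-2-yl)-9-(A-oxymethyl)-1,3,5a,6,9,9a-hexahydro-2-benzoxepine-4-carboxylate
Product: 30 tert-butyl (5aS,6R,9S,9aS)-9-(TBSO)-1-oxo-6-(propan-2-yl)-9-(A′-oxymethyl)-1,3,5a,6,7,8,9,9a-octahydro-2-benzoxepine-4-carboxylate
Conditions: 2-nitrobenzenesulfonohydrazide (excess, in portions), NEt3, CH2Cl2, rt
Reagents that add atoms: none
Why: Diimide reduction should transfer H2 to the 1,1-disubstituted isopropenyl alkene and the cis-disubstituted ring A alkene and spare the three trisubstituted alkenes; no stereocentre is created.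

Step 20
Reactants: 30 tert-butyl (5aS,6R,9S,9aS)-9-(TBSO)-1-oxo-6-(propan-2-yl)-9-(A′-oxymethyl)-1,3,5a,6,7,8,9,9a-octahydro-2-benzoxepine-4-carboxylate
Product: 32 CNP0361406.5, via trimethylsilyl ester 31 (not isolated)
Conditions: TMSOTf, 2,6-lutidine, CH2Cl2, 0 °C; then HF·pyridine, THF/pyridine, 0 °C → rt
Reagents that add atoms: none
Why: Silyl triflate cleavage of the tert-butyl ester to the silyl ester (loss of isobutene), then removal of the silyl ester and the three TBS ethers by HF·pyridine under non-basic conditions, which should avoid retro-aldol cleavage and acyl migration.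

**Compound list**

1 | tert-butyldimethyl(prop-2-yn-1-yloxy)silane | C#CCO[Si](C)(C)C(C)(C)C | starting material
2 | allyl acetate | C=CCOC(C)=O | starting material
3 | (2E)-4-(TBSO-methyl)penta-2,4-dien-1-yl acetate | CC(=O)OC/C=C/C(=C)CO[Si](C)(C)C(C)(C)C | intermediate
4 | but-3-en-2-one | CC(=O)C=C | starting material
5 | [(1S,6R)-6-acetyl-3-(TBSO-methyl)cyclohex-2-en-1-yl]methyl acetate (cis) | CC(=O)OC[C@H]1C=C(CO[Si](C)(C)C(C)(C)C)CC[C@H]1C(C)=O | intermediate
6 | [(1S,6R)-3-(TBSO-methyl)-6-(prop-1-en-2-yl)cyclohex-2-en-1-yl]methyl acetate | CC(=O)OC[C@H]1C=C(CO[Si](C)(C)C(C)(C)C)CC[C@H]1C(C)=C | intermediate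
7 | [(1S,6R)-3-(TBSO-methyl)-6-(prop-1-en-2-yl)cyclohex-2-en-1-yl]methanol | OC[C@H]1C=C(CO[Si](C)(C)C(C)(C)C)CC[C@H]1C(C)=C | intermediate
8 | (1S,6R)-3-(TBSO-methyl)-6-(prop-1-en-2-yl)cyclohex-2-ene-1-carbaldehyde | O=C[C@H]1C=C(CO[Si](C)(C)C(C)(C)C)CC[C@H]1C(C)=C | intermediate
9 | ethyl (2Z)-2-bromo-3-[(1S,6R)-3-(TBSO-methyl)-6-(prop-1-en-2-yl)cyclohex-2-en-1-yl]prop-2-enoate | CCOC(=O)/C(Br)=C/[C@H]1C=C(CO[Si](C)(C)C(C)(C)C)CC[C@H]1C(C)=C | intermediate
10 | ethyl (2E)-2-(hydroxymethyl)-3-[(1R,6R)-3-(TBSO-methyl)-6-(prop-1-en-2-yl)cyclohex-2-en-1-yl]prop-2-enoate | CCOC(=O)/C(CO)=C/[C@H]1C=C(CO[Si](C)(C)C(C)(C)C)CC[C@H]1C(C)=C | intermediate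
11 | (2E)-2-(hydroxymethyl)-3-[(1R,6R)-3-(TBSO-methyl)-6-(prop-1-en-2-yl)cyclohex-2-en-1-yl]prop-2-enoic acid | OC(=O)/C(CO)=C/[C@H]1C=C(CO[Si](C)(C)C(C)(C)C)CC[C@H]1C(C)=C | intermediate
12 | 3-methylbutanal | CC(C)CC=O | starting material
13 | malonic acid | OC(=O)CC(=O)O | starting material
14 | (3E)-5-methylhex-3-enoic acid | CC(C)/C=C/CC(=O)O | intermediate
15 | (3E)-5-methylhex-3-enoyl chloride | CC(C)/C=C/CC(=O)Cl | intermediate
16 | (4E)-1-diazo-6-methylhept-4-en-2-one | CC(C)/C=C/CC(=O)C=[N+]=[N-] | intermediate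
17 | (4E)-1-chloro-6-methylhept-4-en-2-one | CC(C)/C=C/CC(=O)CCl | intermediate
18 | (4E)-6-methyl-2-oxohept-4-en-1-yl (2E)-2-(hydroxymethyl)-3-[(1R,6R)-3-(TBSO-methyl)-6-(prop-1-en-2-yl)cyclohex-2-en-1-yl]prop-2-enoate | CC(C)/C=C/CC(=O)COC(=O)/C(CO)=C/[C@H]1C=C(CO[Si](C)(C)C(C)(C)C)CC[C@H]1C(C)=C | intermediate
19 | (2Z,4E)-2-(TBSO)-6-methylhepta-2,4-dien-1-yl (2E)-2-(TBSO-methyl)-3-[(1R,6R)-3-(TBSO-methyl)-6-(prop-1-en-2-yl)cyclohex-2-en-1-yl]prop-2-enoate | CC(C)/C=C/C=C(\O[Si](C)(C)C(C)(C)C)COC(=O)/C(CO[Si](C)(C)C(C)(C)C)=C/[C@H]1C=C(CO[Si](C)(C)C(C)(C)C)CC[C@H]1C(C)=C | intermediate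
20 | (2E)-4,4-dimethoxybut-2-enal | COC(OC)/C=C/C=O | starting material
21 | tert-butyl acrylate | C=CC(=O)OC(C)(C)C | starting material
22 | tert-butyl (4E)-3-hydroxy-6,6-dimethoxy-2-methylidenehex-4-enoate (racemic) | COC(OC)/C=C/C(O)C(=C)C(=O)OC(C)(C)C | intermediate
23 | tert-butyl (4E)-3-acetoxy-6,6-dimethoxy-2-methylidenehex-4-enoate (racemic) | COC(OC)/C=C/C(OC(C)=O)C(=C)C(=O)OC(C)(C)C | intermediate
24 | tert-butyl (2E,4E)-2-(acetoxymethyl)-6,6-dimethoxyhexa-2,4-dienoate | COC(OC)/C=C/C=C(\COC(C)=O)C(=O)OC(C)(C)C | intermediate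
25 | tert-butyl (2E,4E)-2-(acetoxymethyl)-6-oxohexa-2,4-dienoate | O=C/C=C/C=C(\COC(C)=O)C(=O)OC(C)(C)C | intermediate
26 | tert-butyl (2E)-2-(acetoxymethyl)-3-[(1S,2S,5S,6S)-5-(TBSO)-6-formyl-2-(propan-2-yl)-5-(A-oxymethyl)cyclohex-3-en-1-yl]prop-2-enoate | CC(C)[C@H]1C=C[C@@](O[Si](C)(C)C(C)(C)C)(COC(=O)/C(CO[Si](C)(C)C(C)(C)C)=C/[C@H]2C=C(CO[Si](C)(C)C(C)(C)C)CC[C@H]2C(C)=C)[C@@H](C=O)[C@@H]1/C=C(\COC(C)=O)C(=O)OC(C)(C)C | intermediate
27 | (1S,2S,5S,6S)-6-[(1E)-2-(acetoxymethyl)-3-tert-butoxy-3-oxoprop-1-en-1-yl]-2-(TBSO)-5-(propan-2-yl)-2-(A-oxymethyl)cyclohex-3-ene-1-carboxylic acid | CC(C)[C@H]1C=C[C@@](O[Si](C)(C)C(C)(C)C)(COC(=O)/C(CO[Si](C)(C)C(C)(C)C)=C/[C@H]2C=C(CO[Si](C)(C)C(C)(C)C)CC[C@H]2C(C)=C)[C@@H](C(=O)O)[C@@H]1/C=C(\COC(C)=O)C(=O)OC(C)(C)C | intermediate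
28 | (1S,2S,5S,6S)-6-[(1E)-3-tert-butoxy-2-(hydroxymethyl)-3-oxoprop-1-en-1-yl]-2-(TBSO)-5-(propan-2-yl)-2-(A-oxymethyl)cyclohex-3-ene-1-carboxylic acid | CC(C)[C@H]1C=C[C@@](O[Si](C)(C)C(C)(C)C)(COC(=O)/C(CO[Si](C)(C)C(C)(C)C)=C/[C@H]2C=C(CO[Si](C)(C)C(C)(C)C)CC[C@H]2C(C)=C)[C@@H](C(=O)O)[C@@H]1/C=C(\CO)C(=O)OC(C)(C)C | intermediate
29 | tert-butyl (5aS,6S,9S,9aS)-9-(TBSO)-1-oxo-6-(propan-2-yl)-9-(A-oxymethyl)-1,3,5a,6,9,9a-hexahydro-2-benzoxepine-4-carboxylate | CC(C)[C@H]1C=C[C@@](O[Si](C)(C)C(C)(C)C)(COC(=O)/C(CO[Si](C)(C)C(C)(C)C)=C/[C@H]2C=C(CO[Si](C)(C)C(C)(C)C)CC[C@H]2C(C)=C)[C@H]2C(=O)OCC(C(=O)OC(C)(C)C)=C[C@H]12 | intermediate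
30 | tert-butyl (5aS,6R,9S,9aS)-9-(TBSO)-1-oxo-6-(propan-2-yl)-9-(A′-oxymethyl)-1,3,5a,6,7,8,9,9a-octahydro-2-benzoxepine-4-carboxylate | CC(C)[C@H]1CC[C@@](O[Si](C)(C)C(C)(C)C)(COC(=O)/C(CO[Si](C)(C)C(C)(C)C)=C/[C@H]2C=C(CO[Si](C)(C)C(C)(C)C)CC[C@H]2C(C)C)[C@H]2C(=O)OCC(C(=O)OC(C)(C)C)=C[C@H]12 | intermediate
31 | trimethylsilyl (5aS,6R,9S,9aS)-9-(TBSO)-1-oxo-6-(propan-2-yl)-9-(A′-oxymethyl)-1,3,5a,6,7,8,9,9a-octahydro-2-benzoxepine-4-carboxylate | CC(C)[C@H]1CC[C@@](O[Si](C)(C)C(C)(C)C)(COC(=O)/C(CO[Si](C)(C)C(C)(C)C)=C/[C@H]2C=C(CO[Si](C)(C)C(C)(C)C)CC[C@H]2C(C)C)[C@H]2C(=O)OCC(C(=O)O[Si](C)(C)C)=C[C@H]12 | intermediate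
32 | CNP0361406.5: (5aS,6R,9S,9aS)-9-hydroxy-9-({[(2E)-2-(hydroxymethyl)-3-[(1R,6S)-3-(hydroxymethyl)-6-(propan-2-yl)cyclohex-2-en-1-yl]prop-2-enoyl]oxy}methyl)-1-oxo-6-(propan-2-yl)-1,3,5a,6,7,8,9,9a-octahydro-2-benzoxepine-4-carboxylic acid | CC(C)[C@H]1CC[C@@](O)(COC(=O)/C(=C/[C@H]2C=C(CO)CC[C@H]2C(C)C)CO)[C@H]2C(=O)OCC(C(=O)O)=C[C@H]12 | target

**Step count and risks**

Total steps: 20. Longest linear sequence: 15 (steps 1–7, 10, 11, 15–20).

Steps most likely to fail:

1. Step 15 (Proposed new method). The silyl dienol ether may react through its transoid conformer as a vinylogous Mukaiyama donor, giving open-chain Michael addition, or it may lose its silyl group under the acidic iminium conditions; either would replace cycloaddition, and facial control could also be eroded. Fallback: setting out from 19 and 25, the two components are heated without any catalyst (toluene, BHT, 100 °C, or 10 kbar at rt). This is a known thermal Diels–Alder reaction of a ketone-derived silyloxy diene with an enal, in which only the concerted pathway is open. It should give the endo adduct 26 together with its diastereomer of opposite ring A configuration, the antipodal-ring-A cycloadduct F1; the two are separated by preparative HPLC and the route is rejoined at 26. Absolute control then rests on separation against the enantiopure ring C instead of on the catalyst.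

2. Step 2. Facial discrimination may be insufficient or inverted with the small methyl ketone, and endo selectivity may be incomplete. Fallback: setting out from 3, an iminium-catalysed endo Diels–Alder reaction with acrolein ((5S)-5-benzyl-2,2,3-trimethylimidazolidin-4-one hydrochloride, MeCN/H2O, −20 °C; si-face addition at the α-carbon) should give the cis aldehyde [(1S,6R)-6-formyl-3-(TBSO-methyl)cyclohex-2-en-1-yl]methyl acetate F2. Addition of MeTi(OiPr)3 (THF, −30 °C, selective for the aldehyde over the acetate) then gives the carbinol [(1S,6R)-6-(1-hydroxyethyl)-3-(TBSO-methyl)cyclohex-2-en-1-yl]methyl acetate F3 as a mixture at the carbinol carbon, and Dess–Martin oxidation returns to the route at 5.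

3. Step 18. Acyl transfer at the carboxyl next to the quaternary carbon may be slow, leading to oligomerisation or to acylation of the alcohol by the reagent instead of ring closure. Fallback: setting out from 28, a Mitsunobu lactonisation (PPh3, diisopropyl azodicarboxylate, toluene, high dilution) activates the unhindered primary allylic alcohol instead of the hindered acid and forms the alkyl C–O bond by SN2 attack of the carboxylate. It returns to the route at 29 and makes no new compound (F0).

Further compounds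
F1 | step 15 | tert-butyl (2E)-2-(acetoxymethyl)-3-[(1R,2R,5R,6R)-5-(TBSO)-6-formyl-2-(propan-2-yl)-5-(A-oxymethyl)cyclohex-3-en-1-yl]prop-2-enoate | CC(C)[C@@H]1C=C[C@](O[Si](C)(C)C(C)(C)C)(COC(=O)/C(CO[Si](C)(C)C(C)(C)C)=C/[C@H]2C=C(CO[Si](C)(C)C(C)(C)C)CC[C@H]2C(C)=C)[C@H](C=O)[C@H]1/C=C(\COC(C)=O)C(=O)OC(C)(C)C
F2 | step 2 | [(1S,6R)-6-formyl-3-(TBSO-methyl)cyclohex-2-en-1-yl]methyl acetate | CC(=O)OC[C@H]1C=C(CO[Si](C)(C)C(C)(C)C)CC[C@H]1C=O
F3 | step 2 | [(1S,6R)-6-(1-hydroxyethyl)-3-(TBSO-methyl)cyclohex-2-en-1-yl]methyl acetate | CC(=O)OC[C@H]1C=C(CO[Si](C)(C)C(C)(C)C)CC[C@H]1C(C)O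
F0 | step 18 | none | none
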